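**Retrosynthetic overview**
1. Target 20 ⇐ silyl ether 19 ⇐ allylic alcohol 18 (Mitsunobu inversion installs the C5 propanoate) ⇐ acetate 17 ⇐ alcohol 16.
2. C2–C3 bond (ring B side): chelation-controlled vinylogous Mukaiyama aldol of pyranylidene silyl ether 4 with the β-PMB-oxy aldehyde 15.
3. C4–C5 bond, both stereocentres and the (E)-C6=C7 alkene: isomerisation–Claisen rearrangement of allyl ether 13, with chirality transfer from C7.
4. C8–C7 and C2′–C3′ bonds on ring A: two catalytic enantioselective vinylogous Mukaiyama aldol reactions (the new step) of 7 with enal 10 and of 4 with propanal.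
5. Ring order: one γ-pyrone, 3, is made first from pentan-3-one and propanoic anhydride and serves as both ring A and ring B; no ring is formed later.

**Conventions and assumption**
- TBS = tert-butyldimethylsilyl, TMS = trimethylsilyl, PMB = 4-methoxybenzyl. "Ring-A unit" = 6-[(2R,3S)-3-(TBS-oxy)pentan-2-yl]-3,5-dimethyl-4-oxo-4H-pyran-2-yl.
- Locants C1–C9 are those of the non-6-ene chain of 16–20 (C2 bears ring B, C8 bears ring A); C2′/C3′ are the pentan-2-yl side chain on ring A. The descriptor at C4 changes between 15, 16, 18 and 19 only through CIP priorities.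
- (S,S)-IDPi = the imidodiphosphorimidate Brønsted acid HN[P(=NSO2CF3)(diolate)]2 built from two (S)-3,3′-bis[3,5-bis(trifluoromethyl)phenyl]-1,1′-bi-2-naphthol units; (R,R)-IDPi is its mirror image.
- Assumption: the sense of induction of the new catalytic step cannot be known in advance; (S,S)-IDPi is taken to give the (R)-configured ring-bearing carbon and the (S)-carbinol (syn). If it is the reverse, the two catalyst antipodes are exchanged between steps 3 and 6.

**Route**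

Step 1
Reactants: 1 pentan-3-one; 2 propanoic anhydride
Product: 3 2,6-diethyl-3,5-dimethyl-4H-pyran-4-one
Conditions: 2 (2.2 equiv), polyphosphoric acid, 100 °C
Reagents that add atoms: none
Why: Double C-acylation of the ketone and cyclodehydration of the resulting triketone in polyphosphoric acid is the classical one-pot γ-pyrone synthesis from a dialkyl ketone and an anhydride (no stereocentre).

Step 2
Reactants: 3 2,6-diethyl-3,5-dimethyl-4H-pyran-4-one
Product: 4 tert-butyl{[(2Z)-6-ethyl-2-ethylidene-3,5-dimethyl-2H-pyran-4-yl]oxy}dimethylsilane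
Conditions: TBSOTf, Et3N, CH2Cl2, 0 °C; pentane extraction under argon
Reagents that add atoms: tert-butyldimethylsilyl trifluoromethanesulfonate, CC(C)(C)[Si](C)(C)OS(=O)(=O)C(F)(F)F
Why: Soft enolisation, in which O-silylation of the strongly Lewis-basic pyrone carbonyl acidifies the lateral CH2 so that Et3N removes a proton (anhydrobase formation), the ethylidene methyl turning away from the 3-methyl group (Z) to avoid allylic 1,3-strain.

Step 3
Reactants: 4 tert-butyl{[(2Z)-6-ethyl-2-ethylidene-3,5-dimethyl-2H-pyran-4-yl]oxy}dimethylsilane; 5 propanal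
Product: 6 2-[(2R,3S)-3-(TBS-oxy)pentan-2-yl]-6-ethyl-3,5-dimethyl-4H-pyran-4-one
Conditions: (S,S)-IDPi (2 mol %), toluene, −78 °C; Et3N quench
Reagents that add atoms: none
Why: Proposed new method: the IDPi acid is silylated by 4 to a silylium Lewis acid whose confined chiral anion pairs with O-silylated propanal, the exocyclic carbon of 4 attacks through an open antiperiplanar transition state in which the aldehyde ethyl group avoids the ethylidene methyl (syn, C2′ R and C3′ S by catalyst-controlled face selection), and aromatisation to a 4-silyloxypyrylium ion followed by silyl transfer to the next aldehyde releases 6 as its TBS ether, the closest known reaction type being the disulfonimide- and IDPi-catalysed vinylogous and bisvinylogous Mukaiyama aldol reaction of acyclic silyl dienolates.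

Step 4
Reactants: 6 2-[(2R,3S)-3-(TBS-oxy)pentan-2-yl]-6-ethyl-3,5-dimethyl-4H-pyran-4-one
Product: 7 {[(2Z)-6-[(2R,3S)-3-(TBS-oxy)pentan-2-yl]-2-ethylidene-3,5-dimethyl-2H-pyran-4-yl]oxy}trimethylsilane
Conditions: TMSOTf, Et3N, CH2Cl2, 0 °C; pentane extraction under argon
Reagents that add atoms: trimethylsilyl trifluoromethanesulfonate, C[Si](C)(C)OS(=O)(=O)C(F)(F)F
Why: Same soft enolisation as in step 2, and only the remaining CH2 is deprotonated because an anhydrobase at the tertiary carbon would be a tetrasubstituted alkene clashing with the ring methyl, so C2′ and C3′ are untouched.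

Step 5
Reactants: 8 (2E)-3-ethoxy-2-methylprop-2-enal; 9 (4-methoxyphenyl)methanol
Product: 10 (2E)-3-[(4-methoxybenzyl)oxy]-2-methylprop-2-enal
Conditions: pyridinium p-toluenesulfonate (5 mol %), toluene, 70 °C, 150 mbar (ethanol distilled off)
Reagents that add atoms: none
Why: Acid-catalysed addition–elimination (trans-etherification of a vinylogous formate) driven by removal of ethanol gives the thermodynamically preferred (E)-enol ether.

Step 6
Reactants: 7 {[(2Z)-6-[(2R,3S)-3-(TBS-oxy)pentan-2-yl]-2-ethylidene-3,5-dimethyl-2H-pyran-4-yl]oxy}trimethylsilane; 10 (2E)-3-[(4-methoxybenzyl)oxy]-2-methylprop-2-enal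
Product: 12 2-[(2S,3S,4E)-3-hydroxy-5-(PMB-oxy)-4-methylpent-4-en-2-yl]-6-[(2R,3S)-3-(TBS-oxy)pentan-2-yl]-3,5-dimethyl-4H-pyran-4-one, via trimethylsilyl ether 11 (not isolated)
Conditions: (R,R)-IDPi (3 mol %), toluene, −78 °C; Et3N; then K2CO3 (0.2 equiv), MeOH, 0 °C; Et3N-deactivated silica
Reagents that add atoms: none
Why: Proposed new method: the silylium counteranion catalysis of step 3 with the mirror-image catalyst is applied to a vinylogous formate, whose O-silylated form is a 1-silyloxy-3-alkoxyallyl cation expected to be attacked at the silyloxy-bearing carbon (weaker donor, less hindered terminus), the same syn open transition state setting C8 S and C7 S, and mild methanolysis then removes only the TMS group, the closest known reaction type being IDPi-catalysed Mukaiyama aldol additions of silyl dienolates to aldehydes.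

Step 7
Reactants: 12 2-[(2S,3S,4E)-3-hydroxy-5-(PMB-oxy)-4-methylpent-4-en-2-yl]-6-[(2R,3S)-3-(TBS-oxy)pentan-2-yl]-3,5-dimethyl-4H-pyran-4-one
Product: 13 2-[(2S,3S,4E)-3-(allyloxy)-5-(PMB-oxy)-4-methylpent-4-en-2-yl]-6-[(2R,3S)-3-(TBS-oxy)pentan-2-yl]-3,5-dimethyl-4H-pyran-4-one
Conditions: Et2Zn (0.55 equiv), THF, 0 °C; then allyl acetate, Pd(OAc)2 (5 mol %), 2-(di-tert-butylphosphino)biphenyl (10 mol %), rt
Reagents that add atoms: allyl acetate, C=CCOC(C)=O
Why: Palladium-catalysed allylic etherification of the zinc alkoxide (Tsuji–Trost O-allylation) runs at room temperature without a strong base, so neither retro-aldol cleavage nor loss of the acid-labile enol ether occurs and no stereocentre is touched.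

Step 8
Reactants: 13 2-[(2S,3S,4E)-3-(allyloxy)-5-(PMB-oxy)-4-methylpent-4-en-2-yl]-6-[(2R,3S)-3-(TBS-oxy)pentan-2-yl]-3,5-dimethyl-4H-pyran-4-one
Product: 15 (2S,3S,4E,6S)-3-(PMB-oxy)-2,4-dimethyl-6-(ring-A unit)hept-4-enal, via propenyl ether 14 (not isolated)
Conditions: [IrCl(C8H14)2]2 (1 mol %), PCy3 (6 mol %), NaBPh4 (2 mol %), CH2Cl2/acetone, rt; then PPh3 (6 mol %), ClCH2CH2Cl, 70 °C
Reagents that add atoms: none
Why: Iridium-catalysed isomerisation of the O-allyl group to the (E)-propenyl ether and Claisen rearrangement (isomerisation–Claisen rearrangement) through a chair with the ring-A-bearing substituent equatorial transfers the C7 configuration to C5 and C4 (2,3-syn aldehyde) and gives the (E)-trisubstituted alkene, the terminal alkoxy donor accelerating the shift.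

Step 9
Reactants: 15 (2S,3S,4E,6S)-3-(PMB-oxy)-2,4-dimethyl-6-(ring-A unit)hept-4-enal; 4 tert-butyl{[(2Z)-6-ethyl-2-ethylidene-3,5-dimethyl-2H-pyran-4-yl]oxy}dimethylsilane
Product: 16 2-ethyl-6-[(2R,3S,4R,5S,6E,8S)-3-hydroxy-5-(PMB-oxy)-4,6-dimethyl-8-(ring-A unit)non-6-en-2-yl]-3,5-dimethyl-4H-pyran-4-one
Conditions: MgBr2·OEt2 (4 equiv), 4 (2 equiv), CH2Cl2, −78 → −30 °C; aq NaHCO3
Reagents that add atoms: none
Why: Chelation-controlled vinylogous Mukaiyama aldol addition, in which MgBr2 bridges the aldehyde and PMB-ether oxygens, the cis-disposed C4 methyl and C5 substituent of the chelate shield the same face so that 4 attacks anti to both (3,4-anti and 3,5-anti, C3 S), and the open transition state places the C2 methyl syn to the new hydroxyl (C2 R).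

Step 10
Reactants: 16 2-ethyl-6-[(2R,3S,4R,5S,6E,8S)-3-hydroxy-5-(PMB-oxy)-4,6-dimethyl-8-(ring-A unit)non-6-en-2-yl]-3,5-dimethyl-4H-pyran-4-one
Product: 17 (2R,3S,4R,5S,6E,8S)-2-(6-ethyl-3,5-dimethyl-4-oxo-4H-pyran-2-yl)-5-(PMB-oxy)-4,6-dimethyl-8-(ring-A unit)non-6-en-3-yl acetate
Conditions: Ac2O, DMAP (cat.), pyridine, CH2Cl2, rt
Reagents that add atoms: acetic anhydride, CC(=O)OC(C)=O
Why: DMAP-catalysed acylation of the only free hydroxyl group.

Step 11
Reactants: 17 (2R,3S,4R,5S,6E,8S)-2-(6-ethyl-3,5-dimethyl-4-oxo-4H-pyran-2-yl)-5-(PMB-oxy)-4,6-dimethyl-8-(ring-A unit)non-6-en-3-yl acetate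
Product: 18 (2R,3S,4S,5S,6E,8S)-2-(6-ethyl-3,5-dimethyl-4-oxo-4H-pyran-2-yl)-5-hydroxy-4,6-dimethyl-8-(ring-A unit)non-6-en-3-yl acetate
Conditions: DDQ, CH2Cl2/pH 7 buffer, 0 °C
Reagents that add atoms: none
Why: Oxidative PMB-ether cleavage by DDQ (hydride abstraction to the oxocarbenium ion, then hydrolysis) leaves the acetate, silyl ether, alkene and pyrones untouched.

Step 12
Reactants: 18 (2R,3S,4S,5S,6E,8S)-2-(6-ethyl-3,5-dimethyl-4-oxo-4H-pyran-2-yl)-5-hydroxy-4,6-dimethyl-8-(ring-A unit)non-6-en-3-yl acetate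
Product: 19 (2R,3S,4R,5R,6E,8S)-3-acetoxy-2-(6-ethyl-3,5-dimethyl-4-oxo-4H-pyran-2-yl)-4,6-dimethyl-8-(ring-A unit)non-6-en-5-yl propanoate
Conditions: EtCO2H, PPh3, DIAD, toluene, 0 °C → rt
Reagents that add atoms: propanoic acid, CCC(=O)O
Why: Mitsunobu esterification displaces the activated allylic alcohol with propanoate in an SN2 step with inversion, turning the (5S)-alcohol needed for chelation control in step 9 into the (5R)-propanoate of the target.

Step 13
Reactants: 19 (2R,3S,4R,5R,6E,8S)-3-acetoxy-2-(6-ethyl-3,5-dimethyl-4-oxo-4H-pyran-2-yl)-4,6-dimethyl-8-(ring-A unit)non-6-en-5-yl propanoate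
Product: 20 (2R,3S,4R,5R,6E,8S)-3-acetoxy-2-(6-ethyl-3,5-dimethyl-4-oxo-4H-pyran-2-yl)-8-{6-[(2R,3S)-3-hydroxypentan-2-yl]-3,5-dimethyl-4-oxo-4H-pyran-2-yl}-4,6-dimethylnon-6-en-5-yl propanoate (CNP0265513.2)
Conditions: HF·pyridine, pyridine, THF, 0 °C → rt
Reagents that add atoms: none
Why: Buffered fluoride cleaves the TBS ether without ester cleavage or acyl migration, giving the target with all seven stereocentres and the (E)-alkene in place.

**Compound list**
1 | pentan-3-one | CCC(=O)CC | starting material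
2 | propanoic anhydride | CCC(=O)OC(=O)CC | starting material
3 | 2,6-diethyl-3,5-dimethyl-4H-pyran-4-one | CCc1oc(CC)c(C)c(=O)c1C | intermediate
4 | tert-butyl{[(2Z)-6-ethyl-2-ethylidene-3,5-dimethyl-2H-pyran-4-yl]oxy}dimethylsilane | C/C=C1\OC(CC)=C(C)C(O[Si](C)(C)C(C)(C)C)=C1C | intermediate
5 | propanal | CCC=O | starting material
6 | 2-[(2R,3S)-3-(TBS-oxy)pentan-2-yl]-6-ethyl-3,5-dimethyl-4H-pyran-4-one | CCc1oc([C@H](C)[C@@H](O[Si](C)(C)C(C)(C)C)CC)c(C)c(=O)c1C | intermediate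
7 | {[(2Z)-6-[(2R,3S)-3-(TBS-oxy)pentan-2-yl]-2-ethylidene-3,5-dimethyl-2H-pyran-4-yl]oxy}trimethylsilane | C/C=C1\OC([C@H](C)[C@@H](O[Si](C)(C)C(C)(C)C)CC)=C(C)C(O[Si](C)(C)C)=C1C | intermediate
8 | (2E)-3-ethoxy-2-methylprop-2-enal | CCO/C=C(\C)C=O | starting material
9 | (4-methoxyphenyl)methanol | COc1ccc(CO)cc1 | starting material
10 | (2E)-3-[(4-methoxybenzyl)oxy]-2-methylprop-2-enal | COc1ccc(CO/C=C(\C)C=O)cc1 | intermediate
11 | 2-[(2S,3S,4E)-5-(PMB-oxy)-4-methyl-3-(TMS-oxy)pent-4-en-2-yl]-6-[(2R,3S)-3-(TBS-oxy)pentan-2-yl]-3,5-dimethyl-4H-pyran-4-one | COc1ccc(CO/C=C(\C)[C@@H](O[Si](C)(C)C)[C@H](C)c2oc([C@H](C)[C@@H](O[Si](C)(C)C(C)(C)C)CC)c(C)c(=O)c2C)cc1 | intermediate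
12 | 2-[(2S,3S,4E)-3-hydroxy-5-(PMB-oxy)-4-methylpent-4-en-2-yl]-6-[(2R,3S)-3-(TBS-oxy)pentan-2-yl]-3,5-dimethyl-4H-pyran-4-one | COc1ccc(CO/C=C(\C)[C@@H](O)[C@H](C)c2oc([C@H](C)[C@@H](O[Si](C)(C)C(C)(C)C)CC)c(C)c(=O)c2C)cc1 | intermediate
13 | 2-[(2S,3S,4E)-3-(allyloxy)-5-(PMB-oxy)-4-methylpent-4-en-2-yl]-6-[(2R,3S)-3-(TBS-oxy)pentan-2-yl]-3,5-dimethyl-4H-pyran-4-one | COc1ccc(CO/C=C(\C)[C@@H](OCC=C)[C@H](C)c2oc([C@H](C)[C@@H](O[Si](C)(C)C(C)(C)C)CC)c(C)c(=O)c2C)cc1 | intermediate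
14 | 2-[(2S,3S,4E)-5-(PMB-oxy)-4-methyl-3-[(1E)-prop-1-en-1-yloxy]pent-4-en-2-yl]-6-[(2R,3S)-3-(TBS-oxy)pentan-2-yl]-3,5-dimethyl-4H-pyran-4-one | COc1ccc(CO/C=C(\C)[C@@H](O/C=C/C)[C@H](C)c2oc([C@H](C)[C@@H](O[Si](C)(C)C(C)(C)C)CC)c(C)c(=O)c2C)cc1 | intermediate
15 | (2S,3S,4E,6S)-3-(PMB-oxy)-2,4-dimethyl-6-(ring-A unit)hept-4-enal | COc1ccc(CO[C@H](/C(C)=C/[C@H](C)c2oc([C@H](C)[C@@H](O[Si](C)(C)C(C)(C)C)CC)c(C)c(=O)c2C)[C@H](C)C=O)cc1 | intermediate
16 | 2-ethyl-6-[(2R,3S,4R,5S,6E,8S)-3-hydroxy-5-(PMB-oxy)-4,6-dimethyl-8-(ring-A unit)non-6-en-2-yl]-3,5-dimethyl-4H-pyran-4-one | COc1ccc(CO[C@H](/C(C)=C/[C@H](C)c2oc([C@H](C)[C@@H](O[Si](C)(C)C(C)(C)C)CC)c(C)c(=O)c2C)[C@H](C)[C@H](O)[C@@H](C)c2oc(CC)c(C)c(=O)c2C)cc1 | intermediate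
17 | (2R,3S,4R,5S,6E,8S)-2-(6-ethyl-3,5-dimethyl-4-oxo-4H-pyran-2-yl)-5-(PMB-oxy)-4,6-dimethyl-8-(ring-A unit)non-6-en-3-yl acetate | COc1ccc(CO[C@H](/C(C)=C/[C@H](C)c2oc([C@H](C)[C@@H](O[Si](C)(C)C(C)(C)C)CC)c(C)c(=O)c2C)[C@H](C)[C@H](OC(C)=O)[C@@H](C)c2oc(CC)c(C)c(=O)c2C)cc1 | intermediate
18 | (2R,3S,4S,5S,6E,8S)-2-(6-ethyl-3,5-dimethyl-4-oxo-4H-pyran-2-yl)-5-hydroxy-4,6-dimethyl-8-(ring-A unit)non-6-en-3-yl acetate | O[C@H](/C(C)=C/[C@H](C)c1oc([C@H](C)[C@@H](O[Si](C)(C)C(C)(C)C)CC)c(C)c(=O)c1C)[C@H](C)[C@H](OC(C)=O)[C@@H](C)c1oc(CC)c(C)c(=O)c1C | intermediate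
19 | (2R,3S,4R,5R,6E,8S)-3-acetoxy-2-(6-ethyl-3,5-dimethyl-4-oxo-4H-pyran-2-yl)-4,6-dimethyl-8-(ring-A unit)non-6-en-5-yl propanoate | CCC(=O)O[C@@H](/C(C)=C/[C@H](C)c1oc([C@H](C)[C@@H](O[Si](C)(C)C(C)(C)C)CC)c(C)c(=O)c1C)[C@H](C)[C@H](OC(C)=O)[C@@H](C)c1oc(CC)c(C)c(=O)c1C | intermediate
20 | (2R,3S,4R,5R,6E,8S)-3-acetoxy-2-(6-ethyl-3,5-dimethyl-4-oxo-4H-pyran-2-yl)-8-{6-[(2R,3S)-3-hydroxypentan-2-yl]-3,5-dimethyl-4-oxo-4H-pyran-2-yl}-4,6-dimethylnon-6-en-5-yl propanoate | CCC(=O)O[C@@H](/C(C)=C/[C@H](C)c1oc([C@H](C)[C@@H](O)CC)c(C)c(=O)c1C)[C@H](C)[C@H](OC(C)=O)[C@@H](C)c1oc(CC)c(C)c(=O)c1C | target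

**Step count**
Total step count: 13. Longest linear sequence: 12 steps (steps 1–4 and 6–13; step 5 is a one-step branch).

**Three steps most likely to fail**

Step 3 (first use of the new catalytic aldol). The basic pyrone product may hold the silylium ion as a stable 4-silyloxypyrylium salt and stop turnover, or the ee and syn selectivity may be low. The fallback uses known chemistry; it sets out from 3 and comes back at 6. Compound 3 is deprotonated with LiN(SiMe3)2 in THF at −78 °C and the lithium dienolate is added to propanal 5, the established racemic vinylogous aldol reaction of this pyrone. The racemic syn aldol, rac-2-ethyl-6-[(2R*,3S*)-3-hydroxypentan-2-yl]-3,5-dimethyl-4H-pyran-4-one F1, is purified by chromatography. Lipase-catalysed acylation (Burkholderia cepacia lipase, vinyl acetate) converts the (3R)-carbinol into (2S,3R)-2-(6-ethyl-3,5-dimethyl-4-oxo-4H-pyran-2-yl)pentan-3-yl acetate F2 and leaves 2-ethyl-6-[(2R,3S)-3-hydroxypentan-2-yl]-3,5-dimethyl-4H-pyran-4-one F3 (at most half of the material). F3 is silylated (TBSCl, imidazole, DMF) to give 6.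

Step 6 (second use of the new method, on a vinylogous formate). The donor may attack the alkoxy-bearing terminus instead, the silylium acid may re-ionise the γ-alkoxyallyl silyl ether 11, or the PMB group may be lost. The fallback uses known chemistry; it sets out from 6 and comes back at 12. Compound 6 is deprotonated with LiN(SiMe3)2 (THF, −78 °C) and the lithium dienolate adds 1,2 to enal 10. This gives the carbinol 2-[3-hydroxy-5-(PMB-oxy)-4-methylpent-4-en-2-yl]-6-[(2R,3S)-3-(TBS-oxy)pentan-2-yl]-3,5-dimethyl-4H-pyran-4-one as a mixture of its four side-chain stereoisomers F4. Acylative kinetic resolution of these secondary allylic alcohols with the chiral isothiourea HyperBTM and isobutyric anhydride (iPr2NEt, CHCl3, −40 °C) esterifies the (3R)-carbinols to the (3R)-isobutyrates F5. Of the remaining (3S)-alcohols, the anti isomer 2-[(2R,3S,4E)-3-hydroxy-5-(PMB-oxy)-4-methylpent-4-en-2-yl]-6-[(2R,3S)-3-(TBS-oxy)pentan-2-yl]-3,5-dimethyl-4H-pyran-4-one F6 is removed by chromatography (adjacent stereocentres), leaving 12. The yield is at most a quarter, but every operation is established.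

Step 9 (fragment coupling). MgBr2 may be sequestered by the three basic carbonyl groups, simple syn selectivity may erode, or facial control may be incomplete. The fallback replaces substrate (chelation) control by catalyst control; it sets out from 15 and 3 and comes back at 16. Compound 3 is converted (TMSOTf, Et3N) into the trimethylsilyl dienol ether {[(2Z)-6-ethyl-2-ethylidene-3,5-dimethyl-2H-pyran-4-yl]oxy}trimethylsilane F7. F7 is added to 15 with (S,S)-IDPi at −78 °C, as in step 3. In 15 the Felkin preference and the 1,3-polar preference oppose each other, so the catalyst should decide the face. The product is the C3 trimethylsilyl ether of 16, F8, which is cleaved with K2CO3 in MeOH to give 16.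

**Further compounds**
F1 | step 3 | rac-2-ethyl-6-[(2R*,3S*)-3-hydroxypentan-2-yl]-3,5-dimethyl-4H-pyran-4-one (racemate, both enantiomers shown) | CCc1oc([C@H](C)[C@@H](O)CC)c(C)c(=O)c1C.CCc1oc([C@@H](C)[C@H](O)CC)c(C)c(=O)c1C
F2 | step 3 | (2S,3R)-2-(6-ethyl-3,5-dimethyl-4-oxo-4H-pyran-2-yl)pentan-3-yl acetate | CCc1oc([C@@H](C)[C@H](OC(C)=O)CC)c(C)c(=O)c1C
F3 | step 3 | 2-ethyl-6-[(2R,3S)-3-hydroxypentan-2-yl]-3,5-dimethyl-4H-pyran-4-one | CCc1oc([C@H](C)[C@@H](O)CC)c(C)c(=O)c1C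
F4 | step 6 | 2-[(4E)-3-hydroxy-5-(PMB-oxy)-4-methylpent-4-en-2-yl]-6-[(2R,3S)-3-(TBS-oxy)pentan-2-yl]-3,5-dimethyl-4H-pyran-4-one, mixture of the four C2/C3 side-chain isomers | COc1ccc(CO/C=C(\C)C(O)C(C)c2oc([C@H](C)[C@@H](O[Si](C)(C)C(C)(C)C)CC)c(C)c(=O)c2C)cc1
F5 | step 6 | (3R,4E)-5-(PMB-oxy)-4-methyl-2-{6-[(2R,3S)-3-(TBS-oxy)pentan-2-yl]-3,5-dimethyl-4-oxo-4H-pyran-2-yl}pent-4-en-3-yl 2-methylpropanoate, both C2 epimers | COc1ccc(CO/C=C(\C)[C@H](OC(=O)C(C)C)C(C)c2oc([C@H](C)[C@@H](O[Si](C)(C)C(C)(C)C)CC)c(C)c(=O)c2C)cc1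
F6 | step 6 | 2-[(2R,3S,4E)-3-hydroxy-5-(PMB-oxy)-4-methylpent-4-en-2-yl]-6-[(2R,3S)-3-(TBS-oxy)pentan-2-yl]-3,5-dimethyl-4H-pyran-4-one | COc1ccc(CO/C=C(\C)[C@@H](O)[C@@H](C)c2oc([C@H](C)[C@@H](O[Si](C)(C)C(C)(C)C)CC)c(C)c(=O)c2C)cc1
F7 | step 9 | {[(2Z)-6-ethyl-2-ethylidene-3,5-dimethyl-2H-pyran-4-yl]oxy}trimethylsilane | C/C=C1\OC(CC)=C(C)C(O[Si](C)(C)C)=C1C
F8 | step 9 | 2-ethyl-6-[(2R,3S,4S,5S,6E,8S)-5-(PMB-oxy)-4,6-dimethyl-8-(ring-A unit)-3-(TMS-oxy)non-6-en-2-yl]-3,5-dimethyl-4H-pyran-4-one | COc1ccc(CO[C@H](/C(C)=C/[C@H](C)c2oc([C@H](C)[C@@H](O[Si](C)(C)C(C)(C)C)CC)c(C)c(=O)c2C)[C@H](C)[C@H](O[Si](C)(C)C)[C@@H](C)c2oc(CC)c(C)c(=O)c2C)cc1
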